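**Retrosynthetic overview**
- The (Z)-4-acetoxy-2-enoic acid side chain is the ring-opened, reduced form of a 3-alkylfuran. The last step is a singlet-oxygen dearomatization: furan C5 becomes the C15 acid, furan C2 becomes C16 (CH2OAc), and the Z geometry is inherited from the ring.
- C6–OH and C8=CH2 come from a bicyclic 6-en-8-one by conjugate borylation/oxidation anti to the angular methyl, then methylenation.
- Ring A is closed second, onto the preformed ring B, by a vinylogous SN1 alkylation (C4 cation onto C5 of a dienol silane).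
- Ring B is bought as 3-methylcyclohexenone. A copper-catalysed asymmetric conjugate addition sets the C10 quaternary centre, and the enolate is alkylated at C9 with a 2-(3-furyl)ethyl triflate.
- Ring order: ring B (bought), ring A (step 6), furan ring opened last (step 9).

Assumption: the three starting materials and all reagents named are commercial; positions are given in labdane numbering (ring A = C1–C5 and C10, ring B = C5–C10, side chain C11–C16, exocyclic methylene C17).

**Step 1**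
Reactants: 1 5-bromo-2-methylpent-2-ene
Product: 2 5-bromo-2-methoxy-2-methylpentane
Conditions: MeOH, H2SO4 (5 mol %), 25 °C
Reagents that add atoms: methanol CO
Why: Acid-catalysed Markovnikov hydroalkoxylation (tertiary cation trapped by the solvent) turns the alkene into a tertiary methyl ether that tolerates the magnesium and copper chemistry and later serves as an aprotic cation source.

**Step 2**
Reactants: 3 3-bromofuran
Product: 5 2-(furan-3-yl)ethan-1-ol, via furan-3-yllithium 4 (not isolated)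
Conditions: n-BuLi, THF, −78 °C; oxirane, BF3·OEt2, −78 °C
Reagents that add atoms: oxirane C1CO1
Why: Bromine–lithium exchange at −78 °C (cold enough to stop migration of lithium to C2 of the furan) followed by BF3-promoted epoxide opening by the aryllithium.

**Step 3**
Reactants: 5 2-(furan-3-yl)ethan-1-ol
Product: 6 2-(furan-3-yl)ethyl trifluoromethanesulfonate
Conditions: Tf2O, 2,6-lutidine, CH2Cl2, −78 °C; used at once
Reagents that add atoms: trifluoromethanesulfonic anhydride O=S(=O)(OS(=O)(=O)C(F)(F)F)C(F)(F)F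
Why: O-sulfonylation of the primary alcohol with a hindered pyridine base gives a primary triflate reactive enough to alkylate a magnesium enolate.

**Step 4**
Reactants: 7 3-methylcyclohex-2-en-1-one; 2 5-bromo-2-methoxy-2-methylpentane; 6 2-(furan-3-yl)ethyl trifluoromethanesulfonate
Product: 10 (2S,3R)-2-[2-(furan-3-yl)ethyl]-3-(4-methoxy-4-methylpentyl)-3-methylcyclohexan-1-one, via Grignard reagent 8 (not isolated), via magnesium enolate 9 (not isolated)
Conditions: 2, Mg, Et2O; then 7, Cu(OTf)2 (3 mol %), 1-(1-hydroxy-4-methylpentan-2-yl)-3-(2,4,6-trimethylphenyl)-4,5-dihydroimidazolium hexafluorophosphate (4 mol %, enantiomer that gives the R centre), Et2O, −30 °C; then 6, DMPU, −30 → 0 °C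
Reagents that add atoms: none
Why: Copper–NHC-catalysed asymmetric conjugate addition of the Grignard reagent to the β-methyl enone sets the C10 quaternary centre under catalyst control, and the regiodefined enolate is C-alkylated by the triflate anti to the longer C10 chain (tandem conjugate addition–enolate alkylation), C9 staying epimerisable until step 6.

**Step 5**
Reactants: 10 (2S,3R)-2-[2-(furan-3-yl)ethyl]-3-(4-methoxy-4-methylpentyl)-3-methylcyclohexan-1-one
Product: 11 (5R,6S)-6-[2-(furan-3-yl)ethyl]-5-(4-methoxy-4-methylpentyl)-5-methylcyclohex-2-en-1-one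
Conditions: 2-iodoxybenzoic acid, 4-methoxypyridine N-oxide, DMSO, 25 °C
Reagents that add atoms: none
Why: Dehydrogenation of the ketone through its enol with 2-iodoxybenzoic acid can only run toward C7 because C10 carries no hydrogen, so a single enone (C8=O, C6=C7) forms and no stereocentre is touched.

**Step 6**
Reactants: 11 (5R,6S)-6-[2-(furan-3-yl)ethyl]-5-(4-methoxy-4-methylpentyl)-5-methylcyclohex-2-en-1-one
Product: 14 (1S,4aR,8aR)-1-[2-(furan-3-yl)ethyl]-5,5,8a-trimethyl-4a,5,6,7,8,8a-hexahydronaphthalen-2(1H)-one (trans-fused), via silyl dienol ether 12 (not isolated), via cis-fused enone 13 (not isolated)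
Conditions: TBSOTf, Et3N, CH2Cl2, −78 → −30 °C; pentane filtration; TiCl4, 2,6-di-tert-butyl-4-methylpyridine, CH2Cl2, −78 °C; then NaOMe (cat.), MeOH, 40 °C
Reagents that add atoms: none
Why: Soft enolisation gives the linear (γ) silyl dienol ether because the α′ hydrogen at C9 is tertiary and shielded, TiCl4 ionises the tertiary methyl ether and the C4 cation is captured by C5 in a six-membered intramolecular vinylogous Mukaiyama-type SN1 tert-alkylation (Reetz alkylation) that closes ring A, and methoxide then equilibrates the kinetic cis ring fusion (C5, through the dienolate) and C9 to the more stable trans-fused enone with an equatorial side chain.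

**Step 7**
Reactants: 14 (1S,4aR,8aR)-1-[2-(furan-3-yl)ethyl]-5,5,8a-trimethyl-4a,5,6,7,8,8a-hexahydronaphthalen-2(1H)-one
Product: 16 (1S,4R,4aR,8aR)-1-[2-(furan-3-yl)ethyl]-4-hydroxy-5,5,8a-trimethyloctahydronaphthalen-2(1H)-one, via boryl ketone 15 (not isolated)
Conditions: B2pin2, CuCl (5 mol %), 4,5-bis(diphenylphosphino)-9,9-dimethylxanthene (5 mol %), NaOt-Bu (10 mol %), MeOH (2 equiv), THF, 25 °C; then H2O2, NaH2PO4/Na2HPO4 buffer (pH 7), 0 °C
Reagents that add atoms: hydrogen peroxide OO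
Why: Copper-catalysed conjugate borylation delivers boron to C6 from the face opposite the axial C10 and C4 methyl groups, and stereoretentive C–B oxidation gives the equatorial C6 alcohol trans to the angular methyl.

**Step 8**
Reactants: 16 (1S,4R,4aR,8aR)-1-[2-(furan-3-yl)ethyl]-4-hydroxy-5,5,8a-trimethyloctahydronaphthalen-2(1H)-one
Product: 17 3-{2-[(1R,4R,4aR,8aS)-4-hydroxy-5,5,8a-trimethyl-2-methylidenedecahydronaphthalen-1-yl]ethyl}furan
Conditions: Zn, CH2Br2, TiCl4, THF, 0 → 25 °C
Reagents that add atoms: dibromomethane BrCBr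
Why: Takai–Lombardo methylenation with the non-basic zinc/titanium gem-dimetallic reagent converts the hindered, enolisable β-hydroxy ketone into the exocyclic alkene without retro-aldol cleavage, dehydration or epimerisation at C9.

**Step 9**
Reactants: 17 3-{2-[(1R,4R,4aR,8aS)-4-hydroxy-5,5,8a-trimethyl-2-methylidenedecahydronaphthalen-1-yl]ethyl}furan
Product: 21 (2Z)-3-(acetoxymethyl)-5-[(1R,4R,4aR,8aS)-4-hydroxy-5,5,8a-trimethyl-2-methylidenedecahydronaphthalen-1-yl]pent-2-enoic acid, via furan endoperoxide 18 (not isolated), via hydroxybutenolide 19 (not isolated), via hydroxy carboxylate 20 (not isolated)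
Conditions: O2, hν (visible), 5,10,15,20-tetraphenylporphyrin (1 mol %), i-Pr2NEt, CH2Cl2, −78 °C; solvent switch; NaBH4 (0.6 equiv), THF–H2O, 0 °C; then 1-acetylimidazole, Me4NOH (cat.), H2O–MeCN, 0 °C; NaH2PO4 to pH 4, cold extraction
Reagents that add atoms: dioxygen O=O; 1-acetylimidazole CC(=O)n1ccnc1
Why: Proposed new method: [4+2] addition of singlet oxygen to the furan and amine-induced Kornblum–DeLaMare opening of the endoperoxide at the less hindered C–H (remote from the alkyl group) give the hydroxybutenolide with C15 as carbonyl and C16 as hemiacetal, so C13=C14 is fixed as Z by the ring, borohydride reduces the ring-opened aldehyde to a hydroxy carboxylate that cannot lactonise while basic, and its primary hydroxyl is acetylated by 1-acetylimidazole in water (the carboxylate and the hindered C6–OH do not react) before mild acidification; the closest known reactions are the amine-directed photooxygenation of 3-alkylfurans to γ-hydroxybutenolides with borohydride reduction to butenolides, and the aqueous acetylimidazole acetylation of primary alcohols.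

**Compound list**
1 | 5-bromo-2-methylpent-2-ene | CC(C)=CCCBr | starting material
2 | 5-bromo-2-methoxy-2-methylpentane | COC(C)(C)CCCBr | intermediate
3 | 3-bromofuran | Brc1ccoc1 | starting material
4 | furan-3-yllithium | [Li]c1ccoc1 | intermediate
5 | 2-(furan-3-yl)ethan-1-ol | OCCc1ccoc1 | intermediate
6 | 2-(furan-3-yl)ethyl trifluoromethanesulfonate | O=S(=O)(OCCc1ccoc1)C(F)(F)F | intermediate
7 | 3-methylcyclohex-2-en-1-one | CC1=CC(=O)CCC1 | starting material
8 | (4-methoxy-4-methylpentyl)magnesium bromide | COC(C)(C)CCC[Mg]Br | intermediate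
9 | bromomagnesium (3R)-3-(4-methoxy-4-methylpentyl)-3-methylcyclohex-1-en-1-olate | Br[Mg]OC1=C[C@](C)(CCCC(C)(C)OC)CCC1 | intermediate
10 | (2S,3R)-2-[2-(furan-3-yl)ethyl]-3-(4-methoxy-4-methylpentyl)-3-methylcyclohexan-1-one | O=C1CCC[C@@](C)(CCCC(C)(C)OC)[C@@H]1CCc1ccoc1 | intermediate
11 | (5R,6S)-6-[2-(furan-3-yl)ethyl]-5-(4-methoxy-4-methylpentyl)-5-methylcyclohex-2-en-1-one | O=C1C=CC[C@@](C)(CCCC(C)(C)OC)[C@@H]1CCc1ccoc1 | intermediate
12 | tert-butyl({(5R,6S)-6-[2-(furan-3-yl)ethyl]-5-(4-methoxy-4-methylpentyl)-5-methylcyclohexa-1,3-dien-1-yl}oxy)dimethylsilane | CC(C)(C)[Si](C)(C)OC1=CC=C[C@@](C)(CCCC(C)(C)OC)[C@@H]1CCc1ccoc1 | intermediate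
13 | (1S,4aS,8aR)-1-[2-(furan-3-yl)ethyl]-5,5,8a-trimethyl-4a,5,6,7,8,8a-hexahydronaphthalen-2(1H)-one (cis-fused) | O=C1C=C[C@H]2C(C)(C)CCC[C@@]2(C)[C@@H]1CCc1ccoc1 | intermediate
14 | (1S,4aR,8aR)-1-[2-(furan-3-yl)ethyl]-5,5,8a-trimethyl-4a,5,6,7,8,8a-hexahydronaphthalen-2(1H)-one (trans-fused) | O=C1C=C[C@@H]2C(C)(C)CCC[C@@]2(C)[C@@H]1CCc1ccoc1 | intermediate
15 | (1S,4R,4aR,8aR)-1-[2-(furan-3-yl)ethyl]-5,5,8a-trimethyl-4-(4,4,5,5-tetramethyl-1,3,2-dioxaborolan-2-yl)octahydronaphthalen-2(1H)-one | O=C1C[C@@H](B3OC(C)(C)C(C)(C)O3)[C@@H]2C(C)(C)CCC[C@@]2(C)[C@@H]1CCc1ccoc1 | intermediate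
16 | (1S,4R,4aR,8aR)-1-[2-(furan-3-yl)ethyl]-4-hydroxy-5,5,8a-trimethyloctahydronaphthalen-2(1H)-one | O=C1C[C@@H](O)[C@@H]2C(C)(C)CCC[C@@]2(C)[C@@H]1CCc1ccoc1 | intermediate
17 | 3-{2-[(1R,4R,4aR,8aS)-4-hydroxy-5,5,8a-trimethyl-2-methylidenedecahydronaphthalen-1-yl]ethyl}furan | C=C1C[C@@H](O)[C@@H]2C(C)(C)CCC[C@@]2(C)[C@@H]1CCc1ccoc1 | intermediate
18 | 2,5-endoperoxide of 17 (5-substituted 2,3,7-trioxabicyclo[2.2.1]hept-5-ene; bridgehead configuration not defined) | C=C1C[C@@H](O)[C@@H]2C(C)(C)CCC[C@@]2(C)[C@@H]1CCC1=CC2OOC1O2 | intermediate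
19 | 5-hydroxy-4-{2-[(1R,4R,4aR,8aS)-4-hydroxy-5,5,8a-trimethyl-2-methylidenedecahydronaphthalen-1-yl]ethyl}furan-2(5H)-one (hemiacetal epimers) | C=C1C[C@@H](O)[C@@H]2C(C)(C)CCC[C@@]2(C)[C@@H]1CCC1=CC(=O)OC1O | intermediate
20 | sodium (2Z)-3-(hydroxymethyl)-5-[(1R,4R,4aR,8aS)-4-hydroxy-5,5,8a-trimethyl-2-methylidenedecahydronaphthalen-1-yl]pent-2-enoate | C=C1C[C@@H](O)[C@@H]2C(C)(C)CCC[C@@]2(C)[C@@H]1CC/C(=C/C(=O)[O-])CO.[Na+] | intermediate
21 | (2Z)-3-(acetoxymethyl)-5-[(1R,4R,4aR,8aS)-4-hydroxy-5,5,8a-trimethyl-2-methylidenedecahydronaphthalen-1-yl]pent-2-enoic acid | C=C1C[C@@H](O)[C@@H]2C(C)(C)CCC[C@@]2(C)[C@@H]1CC/C(=C/C(=O)O)COC(C)=O | target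

**Totals**
Total step count: 9. Longest linear sequence: 8 steps (3 to 21, steps 2–9).

**Steps most likely to fail, each with a fallback**

Step 6 (ring A closure). The furan may be attacked by TiCl4 or by the cation, and the dienol silane may form at C9 instead of C5. The fallback keeps the furan out of the Lewis acid step. It sets out from 7: enolate 9 is trapped with commercial 2-bromoethyl trifluoromethanesulfonate instead of 6, which gives (2S,3R)-2-(2-bromoethyl)-3-(4-methoxy-4-methylpentyl)-3-methylcyclohexan-1-one F4. Dehydrogenation as in step 5 gives (5R,6S)-6-(2-bromoethyl)-5-(4-methoxy-4-methylpentyl)-5-methylcyclohex-2-en-1-one F5. Silylation gives tert-butyl{[(5R,6S)-6-(2-bromoethyl)-5-(4-methoxy-4-methylpentyl)-5-methylcyclohexa-1,3-dien-1-yl]oxy}dimethylsilane F6, and TiCl4 closes ring A to (1S,4aS,8aR)-1-(2-bromoethyl)-5,5,8a-trimethyl-4a,5,6,7,8,8a-hexahydronaphthalen-2(1H)-one F7 and its trans-fused epimer (1S,4aR,8aR)-1-(2-bromoethyl)-5,5,8a-trimethyl-4a,5,6,7,8,8a-hexahydronaphthalen-2(1H)-one F8. The bromides are then coupled (Negishi; Pd2(dba)3, P(c-C5H9)3, N-methylimidazole, THF/NMP, 80 °C) with (furan-3-yl)zinc chloride F9, made from 3 with n-BuLi and ZnCl2. The methoxide equilibration of step 6 is run after the coupling, and the sequence comes back to the route at 14.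

Step 9 (one-flask furan opening, reduction, acetylation). The hydroxy carboxylate may relactonise to the butenolide before it is acetylated. The fallback sets out from 17 and stops the photooxygenation at the isolated hydroxybutenolide 19. Alkylation of its carboxylate (K2CO3, allyl bromide, DMF) opens it as prop-2-en-1-yl (2Z)-3-formyl-5-[(1R,4R,4aR,8aS)-4-hydroxy-5,5,8a-trimethyl-2-methylidenedecahydronaphthalen-1-yl]pent-2-enoate F10. Reduction with NaBH4/CeCl3·7H2O at −78 °C gives prop-2-en-1-yl (2Z)-3-(hydroxymethyl)-5-[(1R,4R,4aR,8aS)-4-hydroxy-5,5,8a-trimethyl-2-methylidenedecahydronaphthalen-1-yl]pent-2-enoate F11. This is acetylated in the same flask (Ac2O, pyridine, −20 °C) to prop-2-en-1-yl (2Z)-3-(acetoxymethyl)-5-[(1R,4R,4aR,8aS)-4-hydroxy-5,5,8a-trimethyl-2-methylidenedecahydronaphthalen-1-yl]pent-2-enoate F12. Deallylation with Pd(PPh3)4 and morpholine at 0 °C comes back to the route at 21.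

Step 4 (tandem conjugate addition and alkylation). The magnesium enolate may be too unreactive toward 6, or the triflate may eliminate. The fallback moves the alkylation to the enone stage. It sets out from 7: the conjugate addition is quenched with NH4Cl to give (3R)-3-(4-methoxy-4-methylpentyl)-3-methylcyclohexan-1-one F1. Dehydrogenation with 2-iodoxybenzoic acid gives (5R)-5-(4-methoxy-4-methylpentyl)-5-methylcyclohex-2-en-1-one F2. LDA in THF at −78 °C removes the only sp3 α-hydrogen (C9) to give lithium (3R)-3-(4-methoxy-4-methylpentyl)-3-methylcyclohexa-1,5-dien-1-olate F3, which is alkylated with 6 in THF/HMPA. This comes back to the route at 11 and skips 10.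

**Further compounds**
F1 | step 4 | (3R)-3-(4-methoxy-4-methylpentyl)-3-methylcyclohexan-1-one | O=C1CCC[C@@](C)(CCCC(C)(C)OC)C1
F2 | step 4 | (5R)-5-(4-methoxy-4-methylpentyl)-5-methylcyclohex-2-en-1-one | O=C1C=CC[C@@](C)(CCCC(C)(C)OC)C1
F3 | step 4 | lithium (3R)-3-(4-methoxy-4-methylpentyl)-3-methylcyclohexa-1,5-dien-1-olate | [Li]OC1=C[C@](C)(CCCC(C)(C)OC)CC=C1
F4 | step 6 | (2S,3R)-2-(2-bromoethyl)-3-(4-methoxy-4-methylpentyl)-3-methylcyclohexan-1-one | O=C1CCC[C@@](C)(CCCC(C)(C)OC)[C@@H]1CCBr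
F5 | step 6 | (5R,6S)-6-(2-bromoethyl)-5-(4-methoxy-4-methylpentyl)-5-methylcyclohex-2-en-1-one | O=C1C=CC[C@@](C)(CCCC(C)(C)OC)[C@@H]1CCBr
F6 | step 6 | tert-butyl{[(5R,6S)-6-(2-bromoethyl)-5-(4-methoxy-4-methylpentyl)-5-methylcyclohexa-1,3-dien-1-yl]oxy}dimethylsilane | CC(C)(C)[Si](C)(C)OC1=CC=C[C@@](C)(CCCC(C)(C)OC)[C@@H]1CCBr
F7 | step 6 | (1S,4aS,8aR)-1-(2-bromoethyl)-5,5,8a-trimethyl-4a,5,6,7,8,8a-hexahydronaphthalen-2(1H)-one | O=C1C=C[C@H]2C(C)(C)CCC[C@@]2(C)[C@@H]1CCBr
F8 | step 6 | (1S,4aR,8aR)-1-(2-bromoethyl)-5,5,8a-trimethyl-4a,5,6,7,8,8a-hexahydronaphthalen-2(1H)-one | O=C1C=C[C@@H]2C(C)(C)CCC[C@@]2(C)[C@@H]1CCBr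
F9 | step 6 | (furan-3-yl)zinc chloride | Cl[Zn]c1ccoc1
F10 | step 9 | prop-2-en-1-yl (2Z)-3-formyl-5-[(1R,4R,4aR,8aS)-4-hydroxy-5,5,8a-trimethyl-2-methylidenedecahydronaphthalen-1-yl]pent-2-enoate | C=C1C[C@@H](O)[C@@H]2C(C)(C)CCC[C@@]2(C)[C@@H]1CC/C(=C/C(=O)OCC=C)C=O
F11 | step 9 | prop-2-en-1-yl (2Z)-3-(hydroxymethyl)-5-[(1R,4R,4aR,8aS)-4-hydroxy-5,5,8a-trimethyl-2-methylidenedecahydronaphthalen-1-yl]pent-2-enoate | C=C1C[C@@H](O)[C@@H]2C(C)(C)CCC[C@@]2(C)[C@@H]1CC/C(=C/C(=O)OCC=C)CO
F12 | step 9 | prop-2-en-1-yl (2Z)-3-(acetoxymethyl)-5-[(1R,4R,4aR,8aS)-4-hydroxy-5,5,8a-trimethyl-2-methylidenedecahydronaphthalen-1-yl]pent-2-enoate | C=C1C[C@@H](O)[C@@H]2C(C)(C)CCC[C@@]2(C)[C@@H]1CC/C(=C/C(=O)OCC=C)COC(C)=O
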